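Everything rests on cutting ring B (C5–C10) into a 3,3-disubstituted cyclobutanone (C8, C9, C10, C5) and a silyl alkyne (C6, C7 carrying C11). The cut is offered by C7 bearing the oxygenated C11 and by quaternary C10 lying between two methylenes. One nickel-catalysed (4+2) ring expansion forms C7–C8 and C5–C6, closes the cyclohexenone and sets C10 by choosing which ring bond migrates. The precursor is a 3-methylcyclobutanone with a 3-silyloxy-4-methylpent-4-enyl chain, whose carbinol centre later relays chirality to C5. Ring A is then closed at C4–C5, a Δ3 epoxide gives the 3α,4β-dioxygen pattern, and singlet oxygen installs the C11 hydroperoxide.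

Key step: step 9

Remarks on the chemistry (eudesmane numbering throughout)
- Target read-out: (3R,4R,5R,10R), a trans-decalin. The 3α-acyloxy and 4β-acetoxy groups are trans-diaxial and the 4-methyl is α. The ester is (2S,3R) with its two methyl groups cis, so it derives from tiglic acid.
- Assumption: the antipode of the chiral phosphine L* that makes the correct ring bond migrate has to be found by screening. L* stands for that antipode.
- Cyclobutanone 10 already holds a stereocentre, so its two C8–CH2 bonds are diastereotopic, not enantiotopic. Ligand control is therefore catalyst-controlled diastereoselection, and the minor C10 epimer can be removed as a diastereomer (at 24).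
- A chain on quaternary C10 can reach trigonal C5 only from its own face. Closure therefore gives a cis-decalin with O4 on the α face, whereas the target has 5α-H and 4β-O.
- C4 and C5 are therefore reset on purpose (steps 15 and 18–20). The carbinol is made (S), which is 3β in the bicycle, so that it can serve as the leaving group of the relay.
- A base-mediated vinylogous aldol is avoided for three reasons. C9 would close the same ring size, C3 is α to the C4 ketone, and the extended dienolate can expel the C11 oxygen. C5 is instead marked with bromine and the dienolate is made reductively.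
- Spectator groups are chosen for the later steps. OMe at C11 is small and inert to fluoride, and it leaves only from the saturated ketone enolate. BnMe2Si at C6 is cleaved by fluoride within minutes. TIPS is used at O3.

Step 1
Reactants: 1 ethyl 4-methylpent-4-enoate
Product: 2 N-methoxy-N,4-dimethylpent-4-enamide
Conditions: MeNH(OMe)·HCl, i-PrMgCl, THF, −20 to 0 °C
Reagents that add atoms: N,O-dimethylhydroxylamine hydrochloride CNOC.Cl
Why: Weinreb amide formation from an ester with the chloromagnesium amide is a standard acyl substitution that leaves the isolated olefin untouched.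

Step 2
Reactants: 2 N-methoxy-N,4-dimethylpent-4-enamide, 3 isopropenylmagnesium bromide
Product: 4 2,6-dimethylhepta-1,6-dien-3-one
Conditions: THF, 0 °C; aq. NH4Cl
Reagents that add atoms: none
Why: Grignard addition to a Weinreb amide stops at the chelated tetrahedral adduct, so the isopropenyl ketone (C3, C4, C15 and the sacrificial methylene) is released only on work-up.

Step 3
Reactants: 4 2,6-dimethylhepta-1,6-dien-3-one
Product: 5 (S)-2,6-dimethylhepta-1,6-dien-3-ol
Conditions: (R)-2-methyl-CBS-oxazaborolidine (10 mol %), catecholborane, toluene, −78 °C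
Reagents that add atoms: none
Why: Corey–Bakshi–Shibata reduction with catecholborane avoids olefin hydroboration, and the (R)-oxazaborolidine, reading the α-branched alkenyl group as the large substituent, should deliver hydride to give the (S)-carbinol (future C3, 3β).

Step 4
Reactants: 5 (S)-2,6-dimethylhepta-1,6-dien-3-ol
Product: 6 (S)-2,6-dimethyl-3-(triisopropylsilyloxy)hepta-1,6-diene
Conditions: TIPSOTf, 2,6-lutidine, CH2Cl2, −78 to 0 °C
Reagents that add atoms: triisopropylsilyl triflate CC(C)[Si](OS(=O)(=O)C(F)(F)F)(C(C)C)C(C)C
Why: Silyl triflate silylation of a hindered secondary alcohol gives an ether chosen to outlive zerovalent nickel, the brief fluoride treatment of step 10, radical bromination and divalent samarium.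

Step 5
Reactants: 6 (S)-2,6-dimethyl-3-(triisopropylsilyloxy)hepta-1,6-diene, 7 trichloroacetyl chloride
Product: 9 2,2-dichloro-3-methyl-3-[(3S)-4-methyl-3-(triisopropylsilyloxy)pent-4-enyl]cyclobutanone (both ring epimers), via dichloroketene 8 (not isolated)
Conditions: Zn–Cu couple, Et2O–DME, rt, slow addition of 7
Reagents that add atoms: none
Why: The thermal (2+2) cycloaddition of electrophilic dichloroketene joins its carbonyl carbon to the CH2 terminus of the electron-richer, unhindered 1,1-disubstituted olefin, while the isopropenyl group next to the bulky and inductively withdrawing silyloxy carbon should react much more slowly.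

Step 6
Reactants: 9 dichlorocyclobutanone
Product: 10 3-methyl-3-[(3S)-4-methyl-3-(triisopropylsilyloxy)pent-4-enyl]cyclobutanone
Conditions: Zn, AcOH, rt
Reagents that add atoms: none
Why: Reductive dechlorination of an α,α-dichloroketone with zinc is routine and removes the ring stereocentre, so a single (S)-configured cyclobutanone should result.

Step 7
Reactants: 11 2-methylbut-3-yn-2-ol
Product: 13 3-methoxy-3-methylbut-1-yne, via sodium alkoxide 12 (not isolated)
Conditions: NaH, THF, 0 °C; MeI
Reagents that add atoms: iodomethane CI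
Why: In this Williamson ether synthesis one equivalent of hydride removes only the more acidic hydroxyl proton, so methylation takes place on oxygen.

Step 8
Reactants: 13 3-methoxy-3-methylbut-1-yne
Product: 15 benzyl(3-methoxy-3-methylbut-1-ynyl)dimethylsilane, via lithium acetylide 14 (not isolated)
Conditions: n-BuLi, THF, −78 °C; BnMe2SiCl
Reagents that add atoms: benzylchlorodimethylsilane C[Si](C)(Cl)Cc1ccccc1
Why: C-silylation of a lithium acetylide with a chlorosilane is standard and installs the group that steers the alkyne in step 9.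

Step 9
Reactants: 10 3-methyl-3-[(3S)-4-methyl-3-(triisopropylsilyloxy)pent-4-enyl]cyclobutanone, 15 benzyl(3-methoxy-3-methylbut-1-ynyl)dimethylsilane
Product: 16 (5R)-3-(benzyldimethylsilyl)-2-(2-methoxypropan-2-yl)-5-methyl-5-[(3S)-4-methyl-3-(triisopropylsilyloxy)pent-4-enyl]cyclohex-2-enone
Conditions: Ni(cod)2 (10 mol %), chiral monodentate phosphine L* (neomenthyldiphenylphosphine type, 20 mol %), toluene, 90 °C, slow addition of 15
Reagents that add atoms: none
Why: Proposed new method: zerovalent nickel binds the strained C8 carbonyl and the alkyne and cyclises oxidatively to an oxanickelacyclopentene (C7–C8 formed, silicon-bearing C6 on nickel), β-carbon elimination of one C8–CH2 bond releases the cyclobutane strain to give a seven-membered nickelacycle, and C(sp3)–C(sp2) reductive elimination forms C5–C6. The closest known reactions are the racemic intermolecular insertion of alkynes into 3,3-disubstituted cyclobutanones with Ni(cod)2 and a trialkylphosphine, and the enantioselective intramolecular olefin insertions. Ring B is closed by a formal (4+2) ring expansion, its last bond coming from reductive elimination out of the seven-membered metallacycle. C10 is the only new stereocentre and is set by the ligand, which decides which of the two diastereotopic C8–CH2 bonds migrates; the remote (S)-carbinol has little say but turns the minor C10 epimer into a separable diastereomer. The step needs alkyne regiocontrol, secured by silicon preferring the carbon bound to nickel, and chemoselectivity over alkyne oligomerisation and over the isopropenyl group, secured by slow addition of the hindered alkyne and by the low affinity of nickel for a 1,1-disubstituted olefin.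

Step 10
Reactants: 16 silyl enone
Product: 17 (5S)-2-(2-methoxypropan-2-yl)-5-methyl-5-[(3S)-4-methyl-3-(triisopropylsilyloxy)pent-4-enyl]cyclohex-2-enone
Conditions: Bu4NF, THF, 0 °C, short contact
Reagents that add atoms: none
Why: In this fluoride-induced protodesilylation of a benzyldimethylsilyl alkene, debenzylation gives a fluorosilane whose pentacoordinate form is protonated at C6 within minutes, conditions that a hindered secondary triisopropylsilyl ether and the methyl ether should survive (the descriptor at C10 changes by priority only).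

Step 11
Reactants: 17 enone
Product: 19 (5S)-2-(2-methoxypropan-2-yl)-5-methyl-5-[(3S)-4-oxo-3-(triisopropylsilyloxy)pentyl]cyclohex-2-enone, via ozonide 18 (not isolated)
Conditions: O3, CH2Cl2, −78 °C, Sudan red end-point; Me2S
Reagents that add atoms: ozone [O-][O+]=O
Why: Ozonolysis is selective for the electron-rich 1,1-disubstituted olefin over the electron-poor enone and unmasks the C4 methyl ketone under neutral conditions that leave the adjacent C3 centre intact.

Step 12
Reactants: 19 keto enone
Product: 20 (5R)-4-bromo-2-(2-methoxypropan-2-yl)-5-methyl-5-[(3S)-4-oxo-3-(triisopropylsilyloxy)pentyl]cyclohex-2-enone (both C5 epimers in eudesmane numbering)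
Conditions: NBS, AIBN (cat.), PhCF3, 80 °C
Reagents that add atoms: N-bromosuccinimide O=C1CCC(=O)N1Br
Why: Wohl–Ziegler bromination attacks the only allylic C–H bonds left, those at C5 (γ to the enone), which marks C5 and not the α′ carbon C9 as the future nucleophile, the configuration at C5 being irrelevant.

Step 13
Reactants: 20 γ-bromo enone
Product: 21 4α-hydroxy-11-methoxy-3β-(triisopropylsilyloxy)-5β-eudesm-6-en-8-one (cis-decalin)
Conditions: SmI2 (2.2 equiv), THF, −78 to −40 °C; aq. NH4Cl
Reagents that add atoms: none
Why: In this samarium Barbier (vinylogous Reformatsky) cyclisation, two-electron reduction of the allylic bromide gives the extended dienolate of trivalent samarium regiospecifically and without base, attack through C7 is geometrically impossible, and 6-(enolendo)-exo-trig closure at C5 from the face that carries the tether should give the cis-fused 4α-alcohol, both new centres being cancelled in step 15.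

Step 14
Reactants: 21 hydroxy enone
Product: 23 4α-hydroxy-3β-(triisopropylsilyloxy)-5β-eudesm-7(11)-en-8-one, via β-methoxy ketone 22 (not isolated)
Conditions: LiBH(s-Bu)3 (L-Selectride), THF, −78 °C; MeOH; DBU, rt
Reagents that add atoms: none
Why: 1,4-Reduction of a cyclohexenone whose β-carbon carries hydrogen with a hindered borohydride, followed by E1cB loss of methanol from the β-methoxy ketone, gives the conjugated isopropylidene ketone, and quenching before the elimination prevents over-reduction.

Step 15
Reactants: 23 tertiary alcohol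
Product: 24 3β-(triisopropylsilyloxy)eudesma-4,7(11)-dien-8-one
Conditions: SOCl2, pyridine, 0 °C
Reagents that add atoms: none
Why: Anti E2 dehydration of the axial tertiary chlorosulfite uses the antiperiplanar H5 (H3 is equatorial in the 3β series) to give the tetrasubstituted Δ4 olefin, which cancels the cis fusion and gives a rigid bicycle from which any C10 epimer from step 9 is removed by chromatography.

Step 16
Reactants: 24 silyl ether
Product: 25 3β-hydroxyeudesma-4,7(11)-dien-8-one
Conditions: Bu4NF, THF, rt to 45 °C
Reagents that add atoms: none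
Why: Fluoride cleavage of the silyl ether under longer contact frees the allylic alcohol, and no other fluoride-labile group is left.

Step 17
Reactants: 25 allylic alcohol
Product: 26 3β-formyloxyeudesma-4,7(11)-dien-8-one
Conditions: HCO2Ac, pyridine, CH2Cl2, 0 °C
Reagents that add atoms: acetic formic anhydride CC(=O)OC=O
Why: O-Formylation with the mixed anhydride transfers the more electrophilic formyl group with retention at C3.

Step 18
Reactants: 26 allylic formate
Product: 27 5α-eudesma-3,7(11)-dien-8-one
Conditions: Pd(OAc)2 (5 mol %), PBu3 (5 mol %), THF, rt to 50 °C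
Reagents that add atoms: none
Why: In this Tsuji–Mandai hydrogenolysis, zerovalent palladium ionises the 3β-formate with inversion, decarboxylation leaves a palladium hydride on the α face, and hydride transfer to the more substituted allyl terminus C5 sets 5α-H (trans-decalin) and moves the olefin to C3–C4.

Step 19
Reactants: 27 dienone
Product: 28 3α,4α-epoxy-5α-eudesm-7(11)-en-8-one
Conditions: mCPBA, NaHCO3, CH2Cl2, 0 °C
Reagents that add atoms: 3-chloroperbenzoic acid OOC(=O)c1cccc(Cl)c1
Why: Prilezhaev epoxidation picks the electron-rich trisubstituted Δ3 olefin over the enone and should come from the α face, opposite to the axial C10 methyl.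

Step 20
Reactants: 28 epoxide
Product: 29 4β-acetoxy-3α-hydroxy-5α-eudesm-7(11)-en-8-one
Conditions: AcOH, rt to 40 °C
Reagents that add atoms: acetic acid CC(=O)O
Why: Epoxide acetolysis obeys both the Markovnikov and the Fürst–Plattner rule, acetic acid attacking tertiary C4 from the β face with inversion, so C3 and C4 are set trans-diaxially, no hindered tertiary alcohol has to be acylated and acyl migration is geometrically excluded.

Step 21
Reactants: 30 tiglic acid
Product: 31 (E)-2-methylbut-2-en-1-ol
Conditions: LiAlH4, Et2O, 0 °C to rt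
Reagents that add atoms: none
Why: Hydride reduction of the α,β-unsaturated acid gives the allylic alcohol with the olefin geometry kept.

Step 22
Reactants: 31 (E)-2-methylbut-2-en-1-ol
Product: 32 (2R,3R)-2,3-epoxy-2-methylbutan-1-ol
Conditions: Ti(OiPr)4 (cat.), D-(−)-diisopropyl tartrate (cat.), t-BuOOH, 4 Å sieves, CH2Cl2, −20 °C
Reagents that add atoms: tert-butyl hydroperoxide CC(C)(C)OO
Why: In the Katsuki–Sharpless epoxidation the (E)-olefin geometry fixes the relative configuration (methyl groups cis) and the D-(−)-tartrate fixes the absolute configuration of both epoxide carbons.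

Step 23
Reactants: 32 epoxy alcohol
Product: 33 (2S,3R)-2,3-epoxy-2-methylbutanoic acid
Conditions: TEMPO (cat.), PhI(OAc)2, MeCN–H2O, rt
Reagents that add atoms: water O
Why: Oxoammonium oxidation takes the primary alcohol through the aldehyde hydrate to the acid under nearly neutral conditions that keep the epoxide, the C2 descriptor changing by priority only.

Step 24
Reactants: 29 4β-acetoxy-3α-hydroxy-5α-eudesm-7(11)-en-8-one, 33 (2S,3R)-2,3-epoxy-2-methylbutanoic acid
Product: 35 4β-acetoxy-3α-[(2S,3R)-2,3-epoxy-2-methylbutanoyloxy]-5α-eudesm-7(11)-en-8-one, via mixed anhydride 34 (not isolated)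
Conditions: 2,4,6-Cl3C6H2COCl, Et3N, toluene, rt; 29, DMAP, rt to 60 °C
Reagents that add atoms: none
Why: Yamaguchi esterification activates the α-quaternary acid strongly enough for the axial secondary 3α-alcohol without acid or strong base, so epoxide, acetate and all stereocentres are kept.

Step 25
Reactants: 35 isopropylidene ketone diester
Product: 36 target, 4β-acetoxy-3α-[(2S,3R)-2,3-epoxy-2-methylbutanoyloxy]-11-hydroperoxy-5α-eudesm-6-en-8-one
Conditions: O2, tetraphenylporphyrin (cat.), visible light, CH2Cl2, 0 °C
Reagents that add atoms: oxygen O=O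
Why: In the Schenck ene reaction singlet oxygen attacks the s-cis tetrasubstituted enone with the known geminal selectivity, taking an axial H6 from the branch geminal to the carbonyl and bonding at C11, which gives the tertiary hydroperoxide and the C6–C7 enone without touching a stereocentre.

Compound list
1 | ethyl 4-methylpent-4-enoate | CCOC(=O)CCC(C)=C | starting material
2 | N-methoxy-N,4-dimethylpent-4-enamide | CON(C)C(=O)CCC(C)=C | intermediate
3 | isopropenylmagnesium bromide | CC(=C)[Mg]Br | starting material
4 | 2,6-dimethylhepta-1,6-dien-3-one | CC(=C)C(=O)CCC(C)=C | intermediate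
5 | (S)-2,6-dimethylhepta-1,6-dien-3-ol | CC(=C)[C@@H](O)CCC(C)=C | intermediate
6 | (S)-2,6-dimethyl-3-(triisopropylsilyloxy)hepta-1,6-diene | CC(=C)[C@@H](O[Si](C(C)C)(C(C)C)C(C)C)CCC(C)=C | intermediate
7 | trichloroacetyl chloride | ClC(Cl)(Cl)C(Cl)=O | starting material
8 | dichloroketene | ClC(Cl)=C=O | intermediate
9 | 2,2-dichloro-3-methyl-3-[(3S)-4-methyl-3-(triisopropylsilyloxy)pent-4-enyl]cyclobutanone | CC(=C)[C@@H](O[Si](C(C)C)(C(C)C)C(C)C)CCC1(C)CC(=O)C1(Cl)Cl | intermediate
10 | 3-methyl-3-[(3S)-4-methyl-3-(triisopropylsilyloxy)pent-4-enyl]cyclobutanone | CC(=C)[C@@H](O[Si](C(C)C)(C(C)C)C(C)C)CCC1(C)CC(=O)C1 | intermediate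
11 | 2-methylbut-3-yn-2-ol | CC(C)(O)C#C | starting material
12 | sodium 2-methylbut-3-yn-2-olate | CC(C)([O-])C#C.[Na+] | intermediate
13 | 3-methoxy-3-methylbut-1-yne | COC(C)(C)C#C | intermediate
14 | lithium 3-methoxy-3-methylbut-1-ynide | COC(C)(C)C#[C-].[Li+] | intermediate
15 | benzyl(3-methoxy-3-methylbut-1-ynyl)dimethylsilane | COC(C)(C)C#C[Si](C)(C)Cc1ccccc1 | intermediate
16 | (5R)-3-(benzyldimethylsilyl)-2-(2-methoxypropan-2-yl)-5-methyl-5-[(3S)-4-methyl-3-(triisopropylsilyloxy)pent-4-enyl]cyclohex-2-enone | CC(=C)[C@@H](O[Si](C(C)C)(C(C)C)C(C)C)CC[C@]1(C)CC(=O)C(C(C)(C)OC)=C([Si](C)(C)Cc2ccccc2)C1 | intermediate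
17 | (5S)-2-(2-methoxypropan-2-yl)-5-methyl-5-[(3S)-4-methyl-3-(triisopropylsilyloxy)pent-4-enyl]cyclohex-2-enone | CC(=C)[C@@H](O[Si](C(C)C)(C(C)C)C(C)C)CC[C@]1(C)CC(=O)C(C(C)(C)OC)=CC1 | intermediate
18 | ozonide (1,2,4-trioxolane) of 17 | CC1(OCOO1)[C@@H](O[Si](C(C)C)(C(C)C)C(C)C)CC[C@]2(C)CC(=O)C(C(C)(C)OC)=CC2 | intermediate
19 | (5S)-2-(2-methoxypropan-2-yl)-5-methyl-5-[(3S)-4-oxo-3-(triisopropylsilyloxy)pentyl]cyclohex-2-enone | CC(=O)[C@@H](O[Si](C(C)C)(C(C)C)C(C)C)CC[C@]1(C)CC(=O)C(C(C)(C)OC)=CC1 | intermediate
20 | (5R)-4-bromo-2-(2-methoxypropan-2-yl)-5-methyl-5-[(3S)-4-oxo-3-(triisopropylsilyloxy)pentyl]cyclohex-2-enone | CC(=O)[C@@H](O[Si](C(C)C)(C(C)C)C(C)C)CC[C@]1(C)CC(=O)C(C(C)(C)OC)=CC1Br | intermediate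
21 | 4α-hydroxy-11-methoxy-3β-(triisopropylsilyloxy)-5β-eudesm-6-en-8-one | O[C@@]1(C)[C@H]2C=C(C(C)(C)OC)C(=O)C[C@@]2(C)CC[C@@H]1O[Si](C(C)C)(C(C)C)C(C)C | intermediate
22 | 4α-hydroxy-11-methoxy-3β-(triisopropylsilyloxy)-5β-eudesman-8-one (C7 undefined) | O[C@@]1(C)[C@H]2CC(C(C)(C)OC)C(=O)C[C@@]2(C)CC[C@@H]1O[Si](C(C)C)(C(C)C)C(C)C | intermediate
23 | 4α-hydroxy-3β-(triisopropylsilyloxy)-5β-eudesm-7(11)-en-8-one | O[C@@]1(C)[C@H]2CC(=C(C)C)C(=O)C[C@@]2(C)CC[C@@H]1O[Si](C(C)C)(C(C)C)C(C)C | intermediate
24 | 3β-(triisopropylsilyloxy)eudesma-4,7(11)-dien-8-one | CC1=C2CC(=C(C)C)C(=O)C[C@@]2(C)CC[C@@H]1O[Si](C(C)C)(C(C)C)C(C)C | intermediate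
25 | 3β-hydroxyeudesma-4,7(11)-dien-8-one | CC1=C2CC(=C(C)C)C(=O)C[C@@]2(C)CC[C@@H]1O | intermediate
26 | 3β-formyloxyeudesma-4,7(11)-dien-8-one | CC1=C2CC(=C(C)C)C(=O)C[C@@]2(C)CC[C@@H]1OC=O | intermediate
27 | 5α-eudesma-3,7(11)-dien-8-one | CC1=CCC[C@]2(C)CC(=O)C(=C(C)C)C[C@@H]12 | intermediate
28 | 3α,4α-epoxy-5α-eudesm-7(11)-en-8-one | O1[C@@]2(C)[C@@H]3CC(=C(C)C)C(=O)C[C@@]3(C)CC[C@@H]12 | intermediate
29 | 4β-acetoxy-3α-hydroxy-5α-eudesm-7(11)-en-8-one | CC(=O)O[C@]1(C)[C@@H]2CC(=C(C)C)C(=O)C[C@@]2(C)CC[C@H]1O | intermediate
30 | tiglic acid | C/C=C(\C)C(=O)O | starting material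
31 | (E)-2-methylbut-2-en-1-ol | C/C=C(\C)CO | intermediate
32 | (2R,3R)-2,3-epoxy-2-methylbutan-1-ol | OC[C@@]1(C)O[C@@H]1C | intermediate
33 | (2S,3R)-2,3-epoxy-2-methylbutanoic acid | OC(=O)[C@@]1(C)O[C@@H]1C | intermediate
34 | (2S,3R)-2,3-epoxy-2-methylbutanoic 2,4,6-trichlorobenzoic anhydride | O=C(OC(=O)[C@@]1(C)O[C@@H]1C)c1c(Cl)cc(Cl)cc1Cl | intermediate
35 | 4β-acetoxy-3α-[(2S,3R)-2,3-epoxy-2-methylbutanoyloxy]-5α-eudesm-7(11)-en-8-one | CC(=O)O[C@]1(C)[C@@H]2CC(=C(C)C)C(=O)C[C@@]2(C)CC[C@H]1OC(=O)[C@@]1(C)O[C@@H]1C | intermediate
36 | 4β-acetoxy-3α-[(2S,3R)-2,3-epoxy-2-methylbutanoyloxy]-11-hydroperoxy-5α-eudesm-6-en-8-one | CC(=O)O[C@]1(C)[C@@H]2C=C(C(C)(C)OO)C(=O)C[C@@]2(C)CC[C@H]1OC(=O)[C@@]1(C)O[C@@H]1C | target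

Total step count: 25. Longest linear sequence: 20 steps (1–6, 9–20, 24, 25).

Steps most likely to fail

1. Step 9.
- What may go wrong: oxidative cyclisation may be slow with an alkyne hindered at both ends, the alkyne may oligomerise, or the ligand may discriminate poorly between the two ring bonds.
- Fallback: it sets out from 10 and 15 and gives up catalyst control altogether. The known racemic insertion protocol (Ni(cod)2, PCy3, toluene, 100 °C) should give 16 together with the C10 epimer of the silyl enone F1.
- The stereochemical problem then moves from the metal to a separation. The (S)-carbinol makes the two products diastereomers, which are parted by preparative HPLC, and the route is rejoined at 16.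

2. Step 13.
- What may go wrong: the dienolate may be protonated, or may lose methoxide, before it adds to the hindered ketone.
- Fallback: it sets out from 20 and activates the electrophile instead of the nucleophile. Zinc dust and Me3SiCl in THF should trap the regiodefined dienolate as the keto trimethylsilyl dienol ether F2.
- A vinylogous Mukaiyama aldol reaction (BF3·OEt2, CH2Cl2, −78 °C, aqueous work-up) then closes C4–C5, and the route is rejoined at 21.

3. Step 12.
- What may go wrong: hydrogen may be abstracted at the carbinol C3–H, or ionic bromination may occur at C9.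
- Fallback: it sets out from 17 and brominates ionically before the ketone exists. Iron-catalysed thermodynamic enolisation (MeMgBr, FeCl3 cat., then Me3SiCl, Et3N) should give the extended trimethylsilyl dienol ether F3.
- NBS at −78 °C brominates the γ terminus of F3 to the bromo enone with intact isopropenyl group F4.
- Ozonolysis of F4 through the ozonide F5 (Me2S work-up) rejoins the route at 20.

Further compounds
F1 | step 9 | (5S)-3-(benzyldimethylsilyl)-2-(2-methoxypropan-2-yl)-5-methyl-5-[(3S)-4-methyl-3-(triisopropylsilyloxy)pent-4-enyl]cyclohex-2-enone | CC(=C)[C@@H](O[Si](C(C)C)(C(C)C)C(C)C)CC[C@@]1(C)CC(=O)C(C(C)(C)OC)=C([Si](C)(C)Cc2ccccc2)C1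
F2 | step 13 | keto trimethylsilyl dienol ether (C5=C6, C7=C8–OSiMe3) | CC(=O)[C@@H](O[Si](C(C)C)(C(C)C)C(C)C)CC[C@]1(C)CC(O[Si](C)(C)C)=C(C(C)(C)OC)C=C1
F3 | step 12 | extended trimethylsilyl dienol ether of 17 | CC(=C)[C@@H](O[Si](C(C)C)(C(C)C)C(C)C)CC[C@]1(C)CC(O[Si](C)(C)C)=C(C(C)(C)OC)C=C1
F4 | step 12 | 4-bromo derivative of 17 | CC(=C)[C@@H](O[Si](C(C)C)(C(C)C)C(C)C)CC[C@]1(C)CC(=O)C(C(C)(C)OC)=CC1Br
F5 | step 12 | ozonide of F4 | CC1(OCOO1)[C@@H](O[Si](C(C)C)(C(C)C)C(C)C)CC[C@]2(C)CC(=O)C(C(C)(C)OC)=CC2Br
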